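Readings and results are calculated for an exercise; scatter was added.

At 20.0 s the epsilon run, which is the flask asked about, has made 0.0720 M of product and the eta run 0.0552 M: a ratio of 1.30 for twice the starting material.

| flask | starting material | reagent | free catalyst | remark | time |
|---|---|---|---|---|---|
| epsilon | 0.80 M | 0.84 M | 7 mM | the very flask that is asked about, followed so far |  |
| eta | 0.40 M | 0.84 M | 7 mM | run made earlier |  |
| flask | 0.80 M | 0.840 M | 7.0 mM |  | 4.0 min |

- epsilon (time / s: product / %): 10.0: 5.5; 15.0: 6.9; 20.0: 9.0
- eta (time / s: product / %): 20.0: 13.8; 40.0: 24.3; 60.0: 31.6; 80.0: 37.7; 90.0: 39.4

(standard deviation of a reading: 0.5 percentage points)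

- amount of product in percent of the starting material charged, at 50 s, 2.0 min and 4.0 min

- the numbers in the tables scatter by 0.5 percentage points (one standard deviation)
- what may be going on: reagent + catalyst intermediate A -> spent catalyst; starting material + catalyst intermediate B <-> catalyst intermediate C; reagent + free catalyst <-> catalyst intermediate A; catalyst intermediate A <-> catalyst intermediate B; catalyst intermediate C -> free catalyst + product

Two chemists dispute what stops this flask. The first holds a clock: the catalyst has a fixed lifetime τ, whatever the charge, so equal intervals bring gains that shrink by one constant fraction. In eta, the gain from 40.0 s to 80.0 s is 55.1% of the gain before it, so τ is 67.2 s and the clock's asymptote for eta is 54.2%. That curve returns 40.0% at 90.0 s, against the reading 39.4%. Scaled to the flask's reading at 20.0 s, it gives a ceiling of 35.0% and 18.3%, 29.1% and 34.0% at the asked times.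

The second chemist, whose reckoning this is, follows one catalyst molecule: at each fork it goes on with starting material or dies with reagent. So the turnover number n, product made per catalyst spent, should follow ρ, the concentration of starting material over that of reagent. Eta's readings show no ceiling, and the clock's asymptote belongs to the clock, so this chemist makes a separate rough assumption, despite that opening ratio: the rate follows both the starting material left and the living catalyst. Then L, the logarithm of the starting material charged over that left, is the quantity whose gains shrink by one constant fraction, and in eta the gain from 40.0 s to 80.0 s is 70.0% of the gain before it. That gives an estimated ceiling of 60.4% for eta, an estimate and not a reading, and so n = 34.5 at ρ = 0.388, taken at half that ceiling with one reagent per product. Hence ω = 89.0, the fork odds, n at equal concentrations of the two. The flask's ρ of 0.952 gives n = 84.7 and a ceiling of 74.1%, higher than the clock's.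

The forecast takes the fork's side, “Death and turnover then compete in a way that gives a roughly fixed fractional conversion”, with a ceiling of about 60% where mine gives 74.1%. It says 21%, 38% and 50%.

The flask gives 20.3%, 34.7% and 46.8%.

    reagent + catalyst intermediate A → spent catalyst (k = 0.140 M⁻¹ s⁻¹)
    starting material + catalyst intermediate B ⇌ catalyst intermediate C (K = 0.420 M⁻¹, k = 15.0 M⁻¹ s⁻¹)
    reagent + free catalyst ⇌ catalyst intermediate A (K = 0.190 M⁻¹, k = 44.0 M⁻¹ s⁻¹)
    catalyst intermediate A ⇌ catalyst intermediate B (K = 8.20, k = 10.0 s⁻¹)
    catalyst intermediate C → free catalyst + product (k = 11.0 s⁻¹)

The step to spent catalyst ran beside the round throughout: the flask holds product 11.4% and spent catalyst 21.3% at 0.400 min, then 46.8% and 75.8% at 4.00 min. At that time starting material 53% and reagent 54% remained, so n stood at 70.6, and at 40.0 min at 76.7, beside the 84.7 from ω. The clock keeps eta's first 90.0 s, where it was read. By ω, eta's reading at 90.0 s has spent 60.0% of its catalyst.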